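**Retrosynthetic overview**

1. Ring B (14-membered carbocycle) is closed last at C12–C13 by an intramolecular Ni/Cr alkenyl iodide–aldehyde coupling, which also sets C13.
2. C5–C6 comes from a boron aldol between a (Z,E)-iododienyl methyl ketone and the ring A aldehyde; an Evans–Tishchenko reduction then sets C7-OH and puts the acetate on C5 (1,3-anti) in one step.
3. Ring A (α-methylene-ε-lactone) is formed first, by acyl transfer from an N-acyloxazolidinone to the C4 tertiary alkoxide, followed by Mannich methylenation.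
4. Key bond C1–C14: a Yb(OTf)3-templated radical conjugate addition of the 2,2-dimethoxyethyl radical to an (E)-N-enoyloxazolidinone fixes C1 before either ring exists.
5. C4 comes from (R)-2-methylglycidol; the dienone comes from but-3-yn-2-ol, MeMgBr and but-2-yn-1-ol (anti-carbomagnesiation for 8Z, hydrozirconation for 11E).

Assumption: cembrane numbering is used throughout (C1–C14 ring B, C15–C17 the methylene-acrylate unit, C18–C20 the methyls on C4, C8, C12), ring A is the seven-membered lactone, and the recovered oxazolidinone auxiliary is treated as a reagent.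

**Step 1**
Reactants: 1 (R)-2-methylglycidol; 2 allylmagnesium bromide
Product: 3 (S)-2-methylhex-5-ene-1,2-diol
Conditions: 2 (3 equiv), CuI (10 mol %), THF, −30 to 0 °C; aq. NH4Cl
Reagents that add atoms: none
Why: Copper-catalysed Grignard opening of the epoxide at its unsubstituted CH2 (SN2) attaches C2/C1 to C3, and the C4 carbinol centre is carried over untouched from 1 (the descriptor changes from R to S only because the priorities change).

**Step 2**
Reactants: 3 (S)-2-methylhex-5-ene-1,2-diol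
Product: 4 (S)-2-methyl-1-(triethylsilyloxy)hex-5-en-2-ol
Conditions: Et3SiCl (1.05 equiv), imidazole, CH2Cl2, −20 °C
Reagents that add atoms: chlorotriethylsilane, CC[Si](Cl)(CC)CC
Why: Selective silylation of the primary over the tertiary hydroxyl masks C5-OH and leaves the C4 hydroxyl free for the later lactonisation.

**Step 3**
Reactants: 5 acryloyl chloride
Product: 6 (S)-3-acryloyl-4-(diphenylmethyl)oxazolidin-2-one
Conditions: (S)-4-(diphenylmethyl)oxazolidin-2-one, n-BuLi, THF, −78 °C; then 5, −78 to 0 °C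
Reagents that add atoms: (S)-4-(diphenylmethyl)oxazolidin-2-one (recoverable auxiliary), O=C1N[C@@H](C(c2ccccc2)c2ccccc2)CO1
Why: N-acylation of the lithiated oxazolidinone gives the acrylimide that supplies C15/C16 and the chiral template for the radical step.

**Step 4**
Reactants: 4 (S)-2-methyl-1-(triethylsilyloxy)hex-5-en-2-ol; 6 (S)-3-acryloyl-4-(diphenylmethyl)oxazolidin-2-one
Product: 7 (S)-4-(diphenylmethyl)-3-[(2E,6S)-6-hydroxy-6-methyl-7-(triethylsilyloxy)hept-2-enoyl]oxazolidin-2-one
Conditions: 6 (1.5 equiv), second-generation Hoveyda–Grubbs catalyst (5 mol %), CH2Cl2, 40 °C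
Reagents that add atoms: none
Why: Olefin cross-metathesis between the terminal alkene and the electron-poor acrylimide gives the thermodynamically favoured (E)-enoyl imide with loss of ethylene.

**Step 5** (key step)
Reactants: 7 (S)-4-(diphenylmethyl)-3-[(2E,6S)-6-hydroxy-6-methyl-7-(triethylsilyloxy)hept-2-enoyl]oxazolidin-2-one; 8 2-bromo-1,1-dimethoxyethane
Product: 9 (S)-3-[(3S,6S)-3-(2,2-dimethoxyethyl)-6-hydroxy-6-methyl-7-(triethylsilyloxy)heptanoyl]-4-(diphenylmethyl)oxazolidin-2-one
Conditions: Yb(OTf)3 (1.5 equiv), 8 (8 equiv), Bu3SnH (3 equiv), Et3B (3 equiv)/O2, CH2Cl2–THF (4:1), −78 °C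
Reagents that add atoms: none
Why: In this auxiliary-controlled Giese-type radical conjugate addition Yb(OTf)3 chelates both imide carbonyls and locks the s-cis enoyl rotamer, so the nucleophilic 2,2-dimethoxyethyl radical (Br abstraction from 8 by Bu3Sn•) forms the C1–C14 bond on the face opposite the diphenylmethyl group and gives 1S (dr expected ≥ 20:1) before Bu3SnH quenches the α-radical.

**Step 6**
Reactants: 9 (S)-3-[(3S,6S)-3-(2,2-dimethoxyethyl)-6-hydroxy-6-methyl-7-(triethylsilyloxy)heptanoyl]-4-(diphenylmethyl)oxazolidin-2-one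
Product: 10 (4S,7S)-4-(2,2-dimethoxyethyl)-7-methyl-7-[(triethylsilyloxy)methyl]oxepan-2-one
Conditions: i-PrMgCl (1.1 equiv), THF, 0 °C to rt; aq. NH4Cl
Reagents that add atoms: none
Why: The chloromagnesium alkoxide of the C4 tertiary alcohol attacks the activated exocyclic imide carbonyl (intramolecular alkoxide transacylation of an N-acyloxazolidinone), closing ring A and releasing the auxiliary without touching C1 or C4.

**Step 7**
Reactants: 10 (4S,7S)-4-(2,2-dimethoxyethyl)-7-methyl-7-[(triethylsilyloxy)methyl]oxepan-2-one; 11 N,N-dimethylmethyleneiminium iodide (Eschenmoser's salt)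
Product: 15 (4S,7S)-4-(2,2-dimethoxyethyl)-7-methyl-3-methylidene-7-[(triethylsilyloxy)methyl]oxepan-2-one, via lithium enolate 12 (not isolated), via Mannich base 13 (not isolated), via ammonium iodide 14 (not isolated)
Conditions: LDA, THF, −78 °C; 11, −78 °C to rt; MeI, MeOH, rt; DBU, CH2Cl2, rt
Reagents that add atoms: none
Why: Enolate Mannich reaction at C15 (the only enolisable position), N-quaternisation and E1cB elimination of trimethylamine install the C15=C17 exo-methylene, and the transient C15 stereocentre is destroyed.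

**Step 8**
Reactants: 15 (4S,7S)-4-(2,2-dimethoxyethyl)-7-methyl-3-methylidene-7-[(triethylsilyloxy)methyl]oxepan-2-one
Product: 16 (4S,7S)-7-formyl-4-(2,2-dimethoxyethyl)-7-methyl-3-methylideneoxepan-2-one
Conditions: (COCl)2, DMSO, CH2Cl2, −78 to −40 °C; Et3N, −78 to 0 °C
Reagents that add atoms: none
Why: Swern oxidation applied directly to the primary triethylsilyl ether (activated DMSO cleaves the Si–O bond, then ylide collapse) gives the non-enolisable C5 aldehyde without a separate desilylation.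

**Step 9**
Reactants: 17 but-2-yn-1-ol
Product: 19 (E)-3-iodobut-2-en-1-ol, via alkenylzirconocene 18 (not isolated)
Conditions: Cp2Zr(H)Cl (2.2 equiv), THF, rt; I2, 0 °C
Reagents that add atoms: iodine, II
Why: syn-Hydrozirconation places zirconium on the less hindered, methyl-bearing alkyne carbon, and iodinolysis with retention gives the E alkenyl iodide (future C11=C12).

**Step 10**
Reactants: 19 (E)-3-iodobut-2-en-1-ol
Product: 20 (E)-1-bromo-3-iodobut-2-ene
Conditions: PBr3 (0.4 equiv), Et2O, 0 °C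
Reagents that add atoms: phosphorus tribromide, BrP(Br)Br
Why: SN2 bromination of the primary allylic alcohol leaves the alkene geometry unchanged.

**Step 11**
Reactants: 21 but-3-yn-2-ol (racemic); 22 methylmagnesium bromide; 20 (E)-1-bromo-3-iodobut-2-ene
Product: 24 (3Z,6E)-7-iodo-3-methylocta-3,6-dien-2-ol, via alkenylmagnesium chelate 23 (not isolated)
Conditions: 22 (2.4 equiv), CuI (10 mol %), THF, 0 °C to rt; then 20 (1.6 equiv), 0 °C to rt; aq. NH4Cl
Reagents that add atoms: none
Why: Copper-catalysed anti-carbomagnesiation of the propargylic alkoxide puts methyl on C8 and magnesium on C9 trans to it within a five-membered chelate, so copper-mediated SN2 allylation with retention leaves C7 and C10 cis (8Z) while the 11E iodide is untouched.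

**Step 12**
Reactants: 24 (3Z,6E)-7-iodo-3-methylocta-3,6-dien-2-ol
Product: 25 (3Z,6E)-7-iodo-3-methylocta-3,6-dien-2-one
Conditions: Dess–Martin periodinane, CH2Cl2, 0 °C
Reagents that add atoms: none
Why: Mild, non-basic oxidation of the secondary allylic alcohol gives the methyl ketone without isomerising the Z-enone, and the carbinol stereocentre of 24 is erased.

**Step 13**
Reactants: 25 (3Z,6E)-7-iodo-3-methylocta-3,6-dien-2-one; 16 (4S,7S)-7-formyl-4-(2,2-dimethoxyethyl)-7-methyl-3-methylideneoxepan-2-one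
Product: 27 (4S,7S)-4-(2,2-dimethoxyethyl)-7-[(1R,4Z,7E)-1-hydroxy-8-iodo-4-methyl-3-oxonona-4,7-dien-1-yl]-7-methyl-3-methylideneoxepan-2-one, via boron enolate 26 (not isolated)
Conditions: 25 (1.4 equiv), (−)-Ipc2BCl (1.3 equiv), Et3N, Et2O, 0 °C; 16, −78 to −20 °C; H2O2, MeOH, pH 7 buffer, 0 °C
Reagents that add atoms: none
Why: In this Paterson boron aldol the kinetic methyl-side enolate adds to the Re face of the aldehyde, the reagent preference being matched with the polar Felkin–Anh/Cornforth bias (attack anti to the C4–O bond, past the methyl group), which gives 5R.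

**Step 14**
Reactants: 27 (4S,7S)-4-(2,2-dimethoxyethyl)-7-[(1R,4Z,7E)-1-hydroxy-8-iodo-4-methyl-3-oxonona-4,7-dien-1-yl]-7-methyl-3-methylideneoxepan-2-one; 28 acetaldehyde
Product: 29 (4S,7S)-7-[(1R,3R,4Z,7E)-1-acetoxy-3-hydroxy-8-iodo-4-methylnona-4,7-dien-1-yl]-4-(2,2-dimethoxyethyl)-7-methyl-3-methylideneoxepan-2-one
Conditions: 28 (10 equiv), SmI2 (30 mol %), THF, −10 °C
Reagents that add atoms: none
Why: In the Evans–Tishchenko reduction the samarium-bound hemiacetal of the C5 hydroxyl delivers hydride intramolecularly to the C7 ketone through a chair transition state, giving the 1,3-anti alcohol (7R) and leaving the acetyl group on the C5 oxygen.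

**Step 15**
Reactants: 29 (4S,7S)-7-[(1R,3R,4Z,7E)-1-acetoxy-3-hydroxy-8-iodo-4-methylnona-4,7-dien-1-yl]-4-(2,2-dimethoxyethyl)-7-methyl-3-methylideneoxepan-2-one
Product: 30 2-{(4S,7S)-7-[(1R,3R,4Z,7E)-1-acetoxy-3-hydroxy-8-iodo-4-methylnona-4,7-dien-1-yl]-7-methyl-3-methylidene-2-oxooxepan-4-yl}acetaldehyde
Conditions: LiBF4, MeCN–H2O (50:1), rt
Reagents that add atoms: water, O
Why: Mild Lewis-acid hydrolysis of the dimethyl acetal unmasks the C13 aldehyde without disturbing the allylic alcohol, the acetate or the tertiary lactone.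

**Step 16**
Reactants: 30 2-{(4S,7S)-7-[(1R,3R,4Z,7E)-1-acetoxy-3-hydroxy-8-iodo-4-methylnona-4,7-dien-1-yl]-7-methyl-3-methylidene-2-oxooxepan-4-yl}acetaldehyde
Product: 31 CNP0183491.1, (1S,4S,5R,7R,8Z,11E,13S)-5-acetoxy-7,13-dihydroxycembra-8,11,15(17)-trien-16,4-olide
Conditions: CrCl2 (8 equiv), NiCl2 (10 mol %), Kishi's chiral oxazoline–sulfonamide ligand (antipode giving Re-face attack), Et3N, THF, rt, 2 mM, slow addition of 30
Reagents that add atoms: none
Why: In this Nozaki–Hiyama–Kishi macrocyclisation zerovalent nickel inserts into the C12–I bond, transmetallation gives the alkenylchromium with retention of the 11E geometry, and the ligand-bound chromium delivers it to the Re face of the aldehyde (13S), closing ring B while tolerating the free hydroxyl, the acetate and the methylene lactone.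

**Compound list**

1 | (R)-2-methylglycidol | C[C@@]1(CO)CO1 | starting material
2 | allylmagnesium bromide | C=CC[Mg]Br | starting material
3 | (S)-2-methylhex-5-ene-1,2-diol | O[C@@](CO)(C)CCC=C | intermediate
4 | (S)-2-methyl-1-(triethylsilyloxy)hex-5-en-2-ol | O[C@@](CO[Si](CC)(CC)CC)(C)CCC=C | intermediate
5 | acryloyl chloride | C=CC(Cl)=O | starting material
6 | (S)-3-acryloyl-4-(diphenylmethyl)oxazolidin-2-one | C=CC(=O)N1[C@@H](C(c2ccccc2)c2ccccc2)COC1=O | intermediate
7 | (S)-4-(diphenylmethyl)-3-[(2E,6S)-6-hydroxy-6-methyl-7-(triethylsilyloxy)hept-2-enoyl]oxazolidin-2-one | O[C@@](CO[Si](CC)(CC)CC)(C)CC/C=C/C(=O)N1[C@@H](C(c2ccccc2)c2ccccc2)COC1=O | intermediate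
8 | 2-bromo-1,1-dimethoxyethane | BrCC(OC)OC | starting material
9 | (S)-3-[(3S,6S)-3-(2,2-dimethoxyethyl)-6-hydroxy-6-methyl-7-(triethylsilyloxy)heptanoyl]-4-(diphenylmethyl)oxazolidin-2-one | O[C@@](CO[Si](CC)(CC)CC)(C)CC[C@H](CC(=O)N1[C@@H](C(c2ccccc2)c2ccccc2)COC1=O)CC(OC)OC | intermediate
10 | (4S,7S)-4-(2,2-dimethoxyethyl)-7-methyl-7-[(triethylsilyloxy)methyl]oxepan-2-one | C1C(=O)O[C@@](CO[Si](CC)(CC)CC)(C)CC[C@H]1CC(OC)OC | intermediate
11 | N,N-dimethylmethyleneiminium iodide (Eschenmoser's salt) | C=[N+](C)C.[I-] | starting material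
12 | lithium enolate of 10 | C1=C(O[Li])O[C@@](CO[Si](CC)(CC)CC)(C)CC[C@H]1CC(OC)OC | intermediate
13 | (4S,7S)-3-[(dimethylamino)methyl]-4-(2,2-dimethoxyethyl)-7-methyl-7-[(triethylsilyloxy)methyl]oxepan-2-one (C3 epimers) | CN(C)CC1C(=O)O[C@@](CO[Si](CC)(CC)CC)(C)CC[C@H]1CC(OC)OC | intermediate
14 | trimethylammonium iodide of 13 | C[N+](C)(C)CC1C(=O)O[C@@](CO[Si](CC)(CC)CC)(C)CC[C@H]1CC(OC)OC.[I-] | intermediate
15 | (4S,7S)-4-(2,2-dimethoxyethyl)-7-methyl-3-methylidene-7-[(triethylsilyloxy)methyl]oxepan-2-one | C=C1C(=O)O[C@@](CO[Si](CC)(CC)CC)(C)CC[C@H]1CC(OC)OC | intermediate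
16 | (4S,7S)-7-formyl-4-(2,2-dimethoxyethyl)-7-methyl-3-methylideneoxepan-2-one | C=C1C(=O)O[C@@](C=O)(C)CC[C@H]1CC(OC)OC | intermediate
17 | but-2-yn-1-ol | CC#CCO | starting material
18 | (E)-alkenylzirconocene chloride from 17 (zirconium on C3 and on oxygen) | C/C(=C\CO[Zr](Cl)(C1C=CC=C1)C1C=CC=C1)[Zr](Cl)(C1C=CC=C1)C1C=CC=C1 | intermediate
19 | (E)-3-iodobut-2-en-1-ol | C/C(I)=C\CO | intermediate
20 | (E)-1-bromo-3-iodobut-2-ene | C/C(I)=C\CBr | intermediate
21 | but-3-yn-2-ol (racemic) | CC(O)C#C | starting material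
22 | methylmagnesium bromide | C[Mg]Br | starting material
23 | (Z)-alkenylmagnesium bromide chelate of the 3-methylbut-3-en-2-olate | CC(O[Mg]Br)/C(C)=C\[Mg]Br | intermediate
24 | (3Z,6E)-7-iodo-3-methylocta-3,6-dien-2-ol (racemic at C2) | CC(O)/C(C)=C\C/C=C(\C)I | intermediate
25 | (3Z,6E)-7-iodo-3-methylocta-3,6-dien-2-one | CC(=O)/C(C)=C\C/C=C(\C)I | intermediate
26 | diisopinocampheylboron enolate of 25 (Ipc from (+)-α-pinene; Ipc ring stereocentres not drawn) | C=C(OB(C1CC2CC(C1C)C2(C)C)C1CC2CC(C1C)C2(C)C)/C(C)=C\C/C=C(\C)I | intermediate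
27 | (4S,7S)-4-(2,2-dimethoxyethyl)-7-[(1R,4Z,7E)-1-hydroxy-8-iodo-4-methyl-3-oxonona-4,7-dien-1-yl]-7-methyl-3-methylideneoxepan-2-one | C=C1C(=O)O[C@@]([C@H](O)CC(=O)/C(C)=C\C/C=C(\C)I)(C)CC[C@H]1CC(OC)OC | intermediate
28 | acetaldehyde | CC=O | starting material
29 | (4S,7S)-7-[(1R,3R,4Z,7E)-1-acetoxy-3-hydroxy-8-iodo-4-methylnona-4,7-dien-1-yl]-4-(2,2-dimethoxyethyl)-7-methyl-3-methylideneoxepan-2-one | C=C1C(=O)O[C@@]([C@H](OC(C)=O)C[C@@H](O)/C(C)=C\C/C=C(\C)I)(C)CC[C@H]1CC(OC)OC | intermediate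
30 | 2-{(4S,7S)-7-[(1R,3R,4Z,7E)-1-acetoxy-3-hydroxy-8-iodo-4-methylnona-4,7-dien-1-yl]-7-methyl-3-methylidene-2-oxooxepan-4-yl}acetaldehyde | C=C1C(=O)O[C@@]([C@H](OC(C)=O)C[C@@H](O)/C(C)=C\C/C=C(\C)I)(C)CC[C@H]1CC=O | intermediate
31 | CNP0183491.1, (1S,4S,5R,7R,8Z,11E,13S)-5-acetoxy-7,13-dihydroxycembra-8,11,15(17)-trien-16,4-olide | C=C1C(=O)O[C@@]2(C)CC[C@H]1C[C@H](O)/C(C)=C/C/C=C(/C)[C@H](O)C[C@H]2OC(C)=O | target

**Step count and risks**

Total steps: 16. Longest linear sequence: 11 (steps 1, 2, 4, 5, 6, 7, 8, 13, 14, 15, 16).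

The three steps most likely to fail:

- **Step 5 (radical conjugate addition).** The free tertiary alcohol of 7 may close onto the Yb-activated enoyl imide (oxa-Michael), ethyl radicals from Et3B may compete with the less reactive bromide 8, and the primary β,β-dialkoxy radical is less nucleophilic than the radicals usually used. The fallback sets out from 4 and returns at 10. The tertiary alcohol is acylated with 5 (n-BuLi, THF, −78 °C) to give (S)-2-methyl-1-(triethylsilyloxy)hex-5-en-2-yl acrylate F1. Ring-closing metathesis (second-generation Grubbs catalyst, toluene, 80 °C) then closes ring A to (S)-7-methyl-7-[(triethylsilyloxy)methyl]-6,7-dihydrooxepin-2(5H)-one F2. The radical from 8 is added to this cyclic enoate (Bu3SnH, AIBN, benzene, 80 °C, slow addition), which gives 10 directly. The key bond is still made by radical addition, but C1 is then controlled only by the ring and the C1 epimers must be separated.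

- **Step 6 (lactonisation).** A tertiary alkoxide has to form a seven-membered ring by displacing the auxiliary, and silyl migration or attack at the carbamate carbonyl could intervene. The fallback sets out from 9 and returns at 10. LiOH/H2O2 (THF–H2O, 0 °C) removes the auxiliary to give (3S,6S)-3-(2,2-dimethoxyethyl)-6-hydroxy-6-methyl-7-(triethylsilyloxy)heptanoic acid F3. This hydroxy acid is then cyclised by a Shiina lactonisation (2-methyl-6-nitrobenzoic anhydride, DMAP, toluene, 60 °C, high dilution).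

- **Step 16 (macrocyclisation).** The ring closure may be slow, and the C13 configuration rests on ligand control over an aldehyde that is unbranched at its α-carbon (C14). The fallback sets out from 29 and returns at 31.
  - C7-OH is silylated (TBSOTf, 2,6-lutidine) to the C7 tert-butyldimethylsilyl ether F4.
  - The acetal is hydrolysed (LiBF4, wet MeCN) to the aldehyde F5.
  - Ligand-free CrCl2/NiCl2 coupling in DMSO closes ring B to the C13-epimeric macrocyclic alcohols F6.
  - Dess–Martin oxidation gives the C13 enone F7.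
  - Reagent-controlled 1,2-reduction with (R)-Me-CBS/catecholborane gives the 13S alcohol F8.
  - HF·pyridine removes the silyl group to give 31.

**Further compounds**

F1 | step 5 | (S)-2-methyl-1-(triethylsilyloxy)hex-5-en-2-yl acrylate | C=CC(=O)O[C@@](CO[Si](CC)(CC)CC)(C)CCC=C
F2 | step 5 | (S)-7-methyl-7-[(triethylsilyloxy)methyl]-6,7-dihydrooxepin-2(5H)-one | O=C1O[C@@](CO[Si](CC)(CC)CC)(C)CCC=C1
F3 | step 6 | (3S,6S)-3-(2,2-dimethoxyethyl)-6-hydroxy-6-methyl-7-(triethylsilyloxy)heptanoic acid | O[C@@](CO[Si](CC)(CC)CC)(C)CC[C@H](CC(=O)O)CC(OC)OC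
F4 | step 16 | C7 tert-butyldimethylsilyl ether of 29 | C=C1C(=O)O[C@@]([C@H](OC(C)=O)C[C@@H](O[Si](C)(C)C(C)(C)C)/C(C)=C\C/C=C(\C)I)(C)CC[C@H]1CC(OC)OC
F5 | step 16 | C13 aldehyde from F4 | C=C1C(=O)O[C@@]([C@H](OC(C)=O)C[C@@H](O[Si](C)(C)C(C)(C)C)/C(C)=C\C/C=C(\C)I)(C)CC[C@H]1CC=O
F6 | step 16 | 7-O-tert-butyldimethylsilyl ether of 31 as a mixture of C13 epimers | C=C1C(=O)O[C@@]2(C)CC[C@H]1CC(O)/C(C)=C/C/C=C(/C)[C@H](O[Si](C)(C)C(C)(C)C)C[C@H]2OC(C)=O
F7 | step 16 | 13-oxo-7-O-tert-butyldimethylsilyl macrocycle (C13 enone) | C=C1C(=O)O[C@@]2(C)CC[C@H]1CC(=O)/C(C)=C/C/C=C(/C)[C@H](O[Si](C)(C)C(C)(C)C)C[C@H]2OC(C)=O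
F8 | step 16 | (13S)-7-O-tert-butyldimethylsilyl ether of 31 | C=C1C(=O)O[C@@]2(C)CC[C@H]1C[C@H](O)/C(C)=C/C/C=C(/C)[C@H](O[Si](C)(C)C(C)(C)C)C[C@H]2OC(C)=O
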